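**Strategy**

The seven-membered ring of the guaiane (C1, C5–C10) is reduced to a six-membered one: C5–C10, with the C7 isopropyl group and the C8 oxygen, are the ring carbons of (R)-cryptone, and C1, the single carbon that separates the oxygenated C10 from C5, is left out. The key step puts it back in one operation: methylene transfer to the C10=C5 bond of a silyl enol ether, oxidative scission of the shared C5–C10 cyclopropane bond and loss of HCl deliver the cycloheptenone with C10=O and C1=C5. Its precursor is a 1-trimethylsilyloxycyclohexene carrying the 7β-isopropyl group and a silyl-protected 8α-oxygen. The enone then accepts both cyclopentane arms.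

Key step: step 5

Remark on numbering: guaiane numbering is used throughout (C1/C5 ring fusion; C2–C4 complete the cyclopentane; C6–C10 complete the cycloheptane; C14 is the methyl on C10, C15 the methyl on C4); α is the face of H1 and of the C10 hydroxyl in the target, β that of the C7 isopropyl group and the C8 ester oxygen.

Assumption: (R)-cryptone is bought as the single enantiomer; its stereocentre becomes C7 and is never part of a reacting bond.

Precursor design: O8 carries a TBS group (stable to the zinc carbenoid, to FeCl3 in DMF and to the later organometallic steps), the enol oxygen a trimethylsilyl group (the group FeCl3 removes cleanly), and no other alkene is present when the carbenoid is used.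

**Route**

Step 1
Reactants: 1 (R)-cryptone
Product: 2 (2R,3R,4R)-2,3-epoxy-4-isopropylcyclohexan-1-one (oxirane trans to isopropyl)
Conditions: 30% aqueous H2O2, NaOH (0.2 equiv), MeOH, −10 to 0 °C
Reagents that add atoms: hydrogen peroxide, OO
Why: Weitz–Scheffer nucleophilic epoxidation, in which hydroperoxide anion adds to C3 of the enone on the face opposite the adjacent isopropyl group and the enolate closes the oxirane, so the epoxide should form trans to the isopropyl group (2R,3R); this C3 centre (C8 of the target) is provisional, because it is reset in steps 10 and 11.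

Step 2
Reactants: 2 (2R,3R,4R)-2,3-epoxy-4-isopropylcyclohexan-1-one
Product: 3 (3S,4R)-3-hydroxy-4-isopropylcyclohexan-1-one
Conditions: (PhSe)2, NaBH4, EtOH, rt; then AcOH and 2, 0 °C to rt
Reagents that add atoms: none
Why: Selenium-mediated reductive opening of an α,β-epoxy ketone, in which phenylselenide opens the oxirane at the α-carbon, a second selenide removes selenium and the enolate is protonated, so only the C2–O bond is cleaved and the C3 carbinol keeps its configuration, while the acetic acid buffer suppresses β-elimination back to the enone.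

Step 3
Reactants: 3 (3S,4R)-3-hydroxy-4-isopropylcyclohexan-1-one
Product: 4 (3S,4R)-3-(tert-butyldimethylsilyloxy)-4-isopropylcyclohexan-1-one
Conditions: TBSCl, imidazole, DMF, rt
Reagents that add atoms: tert-butyldimethylsilyl chloride, CC(C)(C)[Si](C)(C)Cl
Why: Standard silylation of a secondary alcohol (silyl chloride/imidazole) under conditions too mild to dehydrate the β-hydroxy ketone; no stereocentre is touched.

Step 4
Reactants: 4 (3S,4R)-3-(tert-butyldimethylsilyloxy)-4-isopropylcyclohexan-1-one
Product: 6 (4R,5S)-5-(tert-butyldimethylsilyloxy)-4-isopropyl-1-(trimethylsilyloxy)cyclohex-1-ene, via lithium enolate 5 (not isolated)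
Conditions: LiN(iPr)2, THF, −78 °C; then Me3SiCl, −78 to 0 °C; non-aqueous work-up
Reagents that add atoms: chlorotrimethylsilane, C[Si](C)(C)Cl
Why: Kinetic enolisation with a hindered lithium amide and O-silylation, in which the C6 protons, remote from the bulky electron-rich silyloxy group at C3, are removed in preference to those at C2 and low-temperature trapping prevents enolate equilibration and β-elimination of silanolate, so the C10=C5 enol ether (guaiane numbering) is obtained; no stereocentre is formed.

Step 5
Reactants: 6 (4R,5S)-5-(tert-butyldimethylsilyloxy)-4-isopropyl-1-(trimethylsilyloxy)cyclohex-1-ene; 7 diiodomethane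
Product: 10 (5R,6S)-6-(tert-butyldimethylsilyloxy)-5-isopropylcyclohept-2-en-1-one, via siloxycyclopropane 8 (not isolated), via β-chloro ketone 9 (not isolated)
Conditions: (a) Et2Zn, CH2I2, CH2Cl2, 0 °C to rt, pyridine quench, filtration, crude carried on; (b) FeCl3, DMF, 0 °C to rt, crude carried on; (c) NaOAc, MeOH, 50 °C
Reagents that add atoms: diiodomethane 7, ICI
Why: The zinc carbenoid EtZnCH2I transfers CH2 to the electron-rich C10=C5 enol ether in a concerted syn [2+1] step (closest known reaction type: the Simmons–Smith/FeCl3 one-carbon homologation of cycloalkanone trimethylsilyl enol ethers to cycloalk-2-enones), which makes C1–C10 and C1–C5. FeCl3 then oxidises the siloxycyclopropane by one electron (trivalent iron becomes divalent iron), the oxygen-centred radical formed on loss of the silyl group undergoes β-scission of the shared C5–C10 bond, the ring-enlarged C5 radical takes chlorine from a second FeCl3, and acetate removes HCl across C1–C5 by E1cB elimination. The three-membered ring closes by cheletropic methylene transfer to one face of the alkene, whereas the seven-membered ring is not closed by a cyclisation at all but released by fragmentation of the zero-atom bridge of the bicyclo[4.1.0]heptane. No stereocentre is created that survives: the two cyclopropane centres (C5, C10) may form on either face because both end up sp2, and C7 and C8 lie outside every bond that changes. The selectivity needed is regiochemical, insertion between C10 and C5 and not between C10 and C9 and cleavage of the internal and not an external cyclopropane bond; the first is fixed by the position of the enol ether made in step 4, the second by the alignment of the ring-fusion bond with the oxygen radical and by the secondary, ring-expanded radical it releases. Chemoselectivity is secured by the absence of any other alkene, by the stability of the TBS ether to FeCl3 in DMF and by chloride being a far better leaving group than the C8 silyloxy group in the elimination.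

Step 6
Reactants: 10 (5R,6S)-6-(tert-butyldimethylsilyloxy)-5-isopropylcyclohept-2-en-1-one; 11 isopropenylmagnesium bromide; 12 allyl iodide
Product: 14 (2R,3S,5R,6S)-2-allyl-6-(tert-butyldimethylsilyloxy)-5-isopropyl-3-(prop-1-en-2-yl)cycloheptan-1-one, via bromomagnesium enolate 13 (not isolated)
Conditions: CH2=C(CH3)MgBr, CuBr·SMe2 (20 mol%), THF, −78 to −40 °C; then allyl iodide, DMPU, −78 to 0 °C
Reagents that add atoms: isopropenylmagnesium bromide 11, CC(=C)[Mg]Br; allyl iodide 12, C=CCI
Why: Copper-catalysed conjugate addition of the alkenyl Grignard reagent followed by C-allylation of the regiodefined magnesium enolate (tandem 1,4-addition/enolate trapping), in which C5 is to be set by the C7 isopropyl group, the alkenyl group being expected to enter on the α-face opposite to it, and allyl iodide then adds to C1 anti to the new C5 substituent, giving the trans arrangement (1R,5S in guaiane numbering) that is also the preferred one at the epimerisable C1.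

Step 7
Reactants: 14 (2R,3S,5R,6S)-2-allyl-6-(tert-butyldimethylsilyloxy)-5-isopropyl-3-(prop-1-en-2-yl)cycloheptan-1-one
Product: 15 (1R,5S,7R,8S)-8-(tert-butyldimethylsilyloxy)-14-norguai-3-en-10-one (trans-fused, H1 α, H5 β)
Conditions: second-generation Grubbs catalyst RuCl2(=CHPh)(PCy3)(H2IMes) (5 mol%), CH2Cl2, 40 °C
Reagents that add atoms: none
Why: Ring-closing metathesis of the allyl group onto the 1,1-disubstituted isopropenyl group with loss of ethene closes the cyclopentene and places the trisubstituted double bond at C3=C4, and the neutral conditions leave the trans ring fusion at the enolisable C1 and the silyl ether untouched.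

Step 8
Reactants: 15 (1R,5S,7R,8S)-8-(tert-butyldimethylsilyloxy)-14-norguai-3-en-10-one; 16 methyllithium
Product: 17 (1R,5S,7R,8S,10R)-8-(tert-butyldimethylsilyloxy)guai-3-en-10-ol (10α-OH, 10β-CH3)
Conditions: MeAl(OAr)2 (3 equiv; Ar = 2,6-di-tert-butyl-4-methylphenyl; made from AlMe3 and ArOH), toluene, −78 °C; then MeLi, Et2O, −78 °C
Reagents that add atoms: methyllithium 16, [Li]C
Why: Amphiphilic carbonyl methylation, in which the very bulky aluminium bis(aryloxide) binds the ketone and screens its more open α-face (the equatorial-type approach syn to H1 that a free methyl–metal reagent is expected to take on this trans-fused cycloheptanone), so methyllithium is forced to add from the β-face and should give the 10β-methyl-10α-carbinol (10R), while the low temperature prevents enolisation towards C1.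

Step 9
Reactants: 17 (1R,5S,7R,8S,10R)-8-(tert-butyldimethylsilyloxy)guai-3-en-10-ol
Product: 18 (1R,5S,7R,8S,10R)-guai-3-ene-8,10-diol (8α,10α)
Conditions: TBAF, THF, rt to 45 °C
Reagents that add atoms: none
Why: Fluoride-mediated cleavage of the hindered secondary TBS ether, to which the tertiary alcohol and the alkene are inert.

Step 10
Reactants: 18 (1R,5S,7R,8S,10R)-guai-3-ene-8,10-diol
Product: 19 (1R,5S,7R,10R)-10-hydroxyguai-3-en-8-one
Conditions: Dess–Martin periodinane, NaHCO3, CH2Cl2, 0 °C to rt
Reagents that add atoms: none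
Why: Dess–Martin oxidation of the only secondary alcohol under buffered, near-neutral conditions, which spare the tertiary aldol-type C10 carbinol (no retro-aldol cleavage or dehydration) and do not epimerise C7 next to the new ketone.

Step 11
Reactants: 19 (1R,5S,7R,10R)-10-hydroxyguai-3-en-8-one
Product: 20 (1R,5S,7R,8R,10R)-guai-3-ene-8,10-diol (8β,10α)
Conditions: Me4NBH(OAc)3, MeCN/AcOH (1:1), −25 °C
Reagents that add atoms: none
Why: Hydroxyl-directed Evans–Saksena reduction, in which the 10α-hydroxyl exchanges an acetate on boron and delivers hydride intramolecularly to the α-face of the C8 carbonyl through a six-membered transition state, so the new hydroxyl should be β, anti to the C10 oxygen and cis to the isopropyl group (8R).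

Step 12
Reactants: 21 isovanillic acid
Product: 23 3-(tert-butyldimethylsilyloxy)-4-methoxybenzoic acid, via bis-silyl derivative 22 (not isolated)
Conditions: TBSCl (2.3 equiv), imidazole, DMF, rt; then AcOH/THF/H2O, rt
Reagents that add atoms: tert-butyldimethylsilyl chloride, CC(C)(C)[Si](C)(C)Cl
Why: Exhaustive silylation of phenol and carboxylic acid followed by selective hydrolysis of the far more labile silyl ester in aqueous acetic acid leaves the aryl silyl ether, which masks the phenol during acylation and epoxidation.

Step 13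
Reactants: 20 (1R,5S,7R,8R,10R)-guai-3-ene-8,10-diol; 23 3-(tert-butyldimethylsilyloxy)-4-methoxybenzoic acid
Product: 25 (1R,5S,7R,8R,10R)-10-hydroxyguai-3-en-8-yl 3-(tert-butyldimethylsilyloxy)-4-methoxybenzoate, via mixed anhydride 24 (not isolated)
Conditions: 23, 2,4,6-trichlorobenzoyl chloride, Et3N, THF, rt; then 20, DMAP, toluene, rt to 40 °C
Reagents that add atoms: 3-(tert-butyldimethylsilyloxy)-4-methoxybenzoic acid 23, COc1ccc(C(=O)O)cc1O[Si](C)(C)C(C)(C)C
Why: Yamaguchi esterification, in which the mixed anhydride transfers the aroyl group through its acylpyridinium salt to the hindered secondary 8β-hydroxyl while the tertiary C10 hydroxyl is unreactive, and since the C8–O bond is not broken the configuration at C8 is retained.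

Step 14
Reactants: 25 (1R,5S,7R,8R,10R)-10-hydroxyguai-3-en-8-yl 3-(tert-butyldimethylsilyloxy)-4-methoxybenzoate
Product: 26 (1R,3R,4S,5S,7R,8R,10R)-3,4-epoxy-10-hydroxyguaian-8-yl 3-(tert-butyldimethylsilyloxy)-4-methoxybenzoate (3α,4α-epoxide)
Conditions: VO(acac)2 (5 mol%), t-BuOOH, CH2Cl2, 0 °C to rt
Reagents that add atoms: tert-butyl hydroperoxide, CC(C)(C)OO
Why: Hydroxyl-directed vanadium-catalysed epoxidation, in which the free 10α-hydroxyl (bishomoallylic to C3) binds the vanadium peroxide and delivers oxygen to the α-face of the only alkene, the β-face being further screened by the β-methyl group on C10, which should give the 3α,4α-epoxide (3R,4S) and leaves the aryl silyl ether and the ester untouched.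

Step 15
Reactants: 26 (1R,3R,4S,5S,7R,8R,10R)-3,4-epoxy-10-hydroxyguaian-8-yl 3-(tert-butyldimethylsilyloxy)-4-methoxybenzoate
Product: 27 (1R,3R,4S,5S,7R,8R,10R)-3,4-epoxy-10-hydroxyguaian-8-yl 3-hydroxy-4-methoxybenzoate (target)
Conditions: TBAF, AcOH, THF, 0 °C
Reagents that add atoms: none
Why: Fluoride cleaves the aryl silyl ether rapidly at 0 °C, and the acetic acid buffer keeps the phenoxide from attacking the ester and protects the epoxy alcohol.

**Compound list**

1 | (R)-cryptone, (4R)-4-isopropylcyclohex-2-en-1-one | O=C1C=C[C@@H](C(C)C)CC1 | starting material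
2 | (2R,3R,4R)-2,3-epoxy-4-isopropylcyclohexan-1-one | O=C1CC[C@H](C(C)C)[C@H]2O[C@@H]12 | intermediate
3 | (3S,4R)-3-hydroxy-4-isopropylcyclohexan-1-one | O=C1CC[C@H](C(C)C)[C@@H](O)C1 | intermediate
4 | (3S,4R)-3-(tert-butyldimethylsilyloxy)-4-isopropylcyclohexan-1-one | O=C1CC[C@H](C(C)C)[C@@H](O[Si](C)(C)C(C)(C)C)C1 | intermediate
5 | lithium (4R,5S)-5-(tert-butyldimethylsilyloxy)-4-isopropylcyclohex-1-en-1-olate (not isolated) | [Li]OC1=CC[C@H](C(C)C)[C@@H](O[Si](C)(C)C(C)(C)C)C1 | intermediate
6 | (4R,5S)-5-(tert-butyldimethylsilyloxy)-4-isopropyl-1-(trimethylsilyloxy)cyclohex-1-ene | C[Si](C)(C)OC1=CC[C@H](C(C)C)[C@@H](O[Si](C)(C)C(C)(C)C)C1 | intermediate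
7 | diiodomethane | ICI | starting material
8 | (3S,4R)-3-(tert-butyldimethylsilyloxy)-4-isopropyl-1-(trimethylsilyloxy)bicyclo[4.1.0]heptane, both cis-fused cyclopropane diastereomers (not isolated) | C[Si](C)(C)OC12CC1C[C@H](C(C)C)[C@@H](O[Si](C)(C)C(C)(C)C)C2 | intermediate
9 | (5R,6S)-6-(tert-butyldimethylsilyloxy)-3-chloro-5-isopropylcycloheptan-1-one, either C3 epimer (not isolated) | O=C1CC(Cl)C[C@H](C(C)C)[C@@H](O[Si](C)(C)C(C)(C)C)C1 | intermediate
10 | (5R,6S)-6-(tert-butyldimethylsilyloxy)-5-isopropylcyclohept-2-en-1-one | O=C1C=CC[C@H](C(C)C)[C@@H](O[Si](C)(C)C(C)(C)C)C1 | intermediate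
11 | isopropenylmagnesium bromide, CH2=C(CH3)MgBr | CC(=C)[Mg]Br | starting material
12 | allyl iodide | C=CCI | starting material
13 | bromomagnesium (3S,5R,6S)-6-(tert-butyldimethylsilyloxy)-5-isopropyl-3-(prop-1-en-2-yl)cyclohept-1-en-1-olate (not isolated) | Br[Mg]OC1=C[C@@H](C(C)=C)C[C@H](C(C)C)[C@@H](O[Si](C)(C)C(C)(C)C)C1 | intermediate
14 | (2R,3S,5R,6S)-2-allyl-6-(tert-butyldimethylsilyloxy)-5-isopropyl-3-(prop-1-en-2-yl)cycloheptan-1-one | O=C1[C@H](CC=C)[C@@H](C(C)=C)C[C@H](C(C)C)[C@@H](O[Si](C)(C)C(C)(C)C)C1 | intermediate
15 | (1R,5S,7R,8S)-8-(tert-butyldimethylsilyloxy)-14-norguai-3-en-10-one | O=C1[C@@H]2CC=C(C)[C@H]2C[C@H](C(C)C)[C@@H](O[Si](C)(C)C(C)(C)C)C1 | intermediate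
16 | methyllithium | [Li]C | starting material
17 | (1R,5S,7R,8S,10R)-8-(tert-butyldimethylsilyloxy)guai-3-en-10-ol | CC(C)(C)[Si](C)(C)O[C@H]1C[C@@](C)(O)[C@@H]2CC=C(C)[C@H]2C[C@@H]1C(C)C | intermediate
18 | (1R,5S,7R,8S,10R)-guai-3-ene-8,10-diol (8α,10α) | O[C@H]1C[C@@](C)(O)[C@@H]2CC=C(C)[C@H]2C[C@@H]1C(C)C | intermediate
19 | (1R,5S,7R,10R)-10-hydroxyguai-3-en-8-one | O=C1C[C@@](C)(O)[C@@H]2CC=C(C)[C@H]2C[C@@H]1C(C)C | intermediate
20 | (1R,5S,7R,8R,10R)-guai-3-ene-8,10-diol (8β,10α) | O[C@@H]1C[C@@](C)(O)[C@@H]2CC=C(C)[C@H]2C[C@@H]1C(C)C | intermediate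
21 | isovanillic acid, 3-hydroxy-4-methoxybenzoic acid | COc1ccc(C(=O)O)cc1O | starting material
22 | tert-butyldimethylsilyl 3-(tert-butyldimethylsilyloxy)-4-methoxybenzoate (not isolated) | COc1ccc(C(=O)O[Si](C)(C)C(C)(C)C)cc1O[Si](C)(C)C(C)(C)C | intermediate
23 | 3-(tert-butyldimethylsilyloxy)-4-methoxybenzoic acid | COc1ccc(C(=O)O)cc1O[Si](C)(C)C(C)(C)C | intermediate
24 | 3-(tert-butyldimethylsilyloxy)-4-methoxybenzoic 2,4,6-trichlorobenzoic anhydride (not isolated) | COc1ccc(C(=O)OC(=O)c2c(Cl)cc(Cl)cc2Cl)cc1O[Si](C)(C)C(C)(C)C | intermediate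
25 | (1R,5S,7R,8R,10R)-10-hydroxyguai-3-en-8-yl 3-(tert-butyldimethylsilyloxy)-4-methoxybenzoate | COc1ccc(C(=O)O[C@@H]2C[C@@](C)(O)[C@@H]3CC=C(C)[C@H]3C[C@@H]2C(C)C)cc1O[Si](C)(C)C(C)(C)C | intermediate
26 | (1R,3R,4S,5S,7R,8R,10R)-3,4-epoxy-10-hydroxyguaian-8-yl 3-(tert-butyldimethylsilyloxy)-4-methoxybenzoate | COc1ccc(C(=O)O[C@@H]2C[C@@](C)(O)[C@@H]3C[C@H]4O[C@@]4(C)[C@H]3C[C@@H]2C(C)C)cc1O[Si](C)(C)C(C)(C)C | intermediate
27 | (1R,3R,4S,5S,7R,8R,10R)-3,4-epoxy-10-hydroxyguaian-8-yl 3-hydroxy-4-methoxybenzoate | COc1ccc(C(=O)O[C@@H]2C[C@@](C)(O)[C@@H]3C[C@H]4O[C@@]4(C)[C@H]3C[C@@H]2C(C)C)cc1O | target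

**Step count and risk**

Total steps: 15. Longest linear sequence: 14 steps (steps 1–11 and 13–15, from 1); step 12 is a one-step side branch.

The three steps most likely to fail, most doubtful first:

Step 6, facial selectivity and enolate trapping. The control element is weak: an equatorial isopropyl group 1,3 to the reacting carbon of a flexible cycloheptenone. Attack on the convex face of the chair enone could instead place the alkenyl group cis to the isopropyl group, which is the wrong C5 configuration. Proton transfer during the slow allylation could also scramble the enolate or expel silanolate from C8. The fallback sets out from 10 and comes back at 14, and puts C5 under catalyst control. Rhodium-catalysed Hayashi–Miyaura addition of isopropenylboronic acid pinacol ester to 10, with [Rh(cod)Cl]2/(S)-BINAP and aqueous KOH in dioxane, should give (3S,5R,6S)-6-(tert-butyldimethylsilyloxy)-5-isopropyl-3-(prop-1-en-2-yl)cycloheptan-1-one F1; the ligand enantiomer is the one expected, by analogy with cyclohept-2-enone itself, to send the alkenyl group to the α-face. LiN(iPr)2 at −78 °C then forms, away from the silyloxy-bearing carbon as in step 4, the lithium (3S,5R,6S)-6-(tert-butyldimethylsilyloxy)-5-isopropyl-3-(prop-1-en-2-yl)cyclohept-1-en-1-olate F2, which is allylated with allyl iodide anti to the isopropenyl group to give 14.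

Step 8, facial selectivity of methyl delivery. If the hindered ketone is not fully bound by the aluminium reagent, free methyllithium can add from the α-face and give the C10 epimer, and enolisation would erode the trans ring fusion. The fallback sets out from 15 and comes back at 18; the carbinol oxygen is delivered by a hydroxyl-directed epoxidation instead of a carbonyl addition. Non-basic methylenation of 15 (Zn, CH2Br2, TiCl4) gives (1R,5S,7R,8S)-8-(tert-butyldimethylsilyloxy)guaia-3,10(14)-diene F3. TBAF frees the homoallylic alcohol (1R,5S,7R,8S)-guaia-3,10(14)-dien-8-ol F4. VO(acac)2/t-BuOOH, directed by the 8α-hydroxyl, should epoxidise only the exocyclic alkene from the α-face to give (1R,5S,7R,8S,10R)-10,14-epoxyguai-3-en-8-ol F5. LiAlH4 opens the oxirane at its CH2 terminus and gives diol 18.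

Step 5, the key step. Premature loss of the trimethylsilyl group (zinc iodide, adventitious acid) would give a cyclopropanol that opens at an external bond to the 2-methylcyclohexanone. FeCl3 or the basic elimination could also attack the C8 silyloxy group (desilylation, β-elimination). The fallback sets out from 4 and comes back at 10; the ketone, not its enol ether, is homologated. Me3SiCHN2/AlMe3 should insert the CHSiMe3 unit on the C5 side of 4, because the CH2 that is not deactivated by the β-silyloxy group migrates, to give (5R,6S)-6-(tert-butyldimethylsilyloxy)-5-isopropyl-2-(trimethylsilyl)cycloheptan-1-one F6. This is protodesilylated on work-up to (3S,4R)-3-(tert-butyldimethylsilyloxy)-4-isopropylcycloheptan-1-one F7. Kinetic enolisation and silylation as in step 4 give lithium (5R,6S)-6-(tert-butyldimethylsilyloxy)-5-isopropylcyclohept-1-en-1-olate F8 and then (5R,6S)-6-(tert-butyldimethylsilyloxy)-5-isopropyl-1-(trimethylsilyloxy)cyclohept-1-ene F9. Saegusa–Ito oxidation with Pd(OAc)2 introduces the C1=C5 double bond of 10.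

**Further compounds**

F1 | step 6 | (3S,5R,6S)-6-(tert-butyldimethylsilyloxy)-5-isopropyl-3-(prop-1-en-2-yl)cycloheptan-1-one | O=C1C[C@@H](C(C)=C)C[C@H](C(C)C)[C@@H](O[Si](C)(C)C(C)(C)C)C1
F2 | step 6 | lithium (3S,5R,6S)-6-(tert-butyldimethylsilyloxy)-5-isopropyl-3-(prop-1-en-2-yl)cyclohept-1-en-1-olate | [Li]OC1=C[C@@H](C(C)=C)C[C@H](C(C)C)[C@@H](O[Si](C)(C)C(C)(C)C)C1
F3 | step 8 | (1R,5S,7R,8S)-8-(tert-butyldimethylsilyloxy)guaia-3,10(14)-diene | CC(C)(C)[Si](C)(C)O[C@H]1CC(=C)[C@@H]2CC=C(C)[C@H]2C[C@@H]1C(C)C
F4 | step 8 | (1R,5S,7R,8S)-guaia-3,10(14)-dien-8-ol | O[C@H]1CC(=C)[C@@H]2CC=C(C)[C@H]2C[C@@H]1C(C)C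
F5 | step 8 | (1R,5S,7R,8S,10R)-10,14-epoxyguai-3-en-8-ol | O[C@H]1C[C@@]3(OC3)[C@@H]2CC=C(C)[C@H]2C[C@@H]1C(C)C
F6 | step 5 | (5R,6S)-6-(tert-butyldimethylsilyloxy)-5-isopropyl-2-(trimethylsilyl)cycloheptan-1-one, either C2 epimer | O=C1C([Si](C)(C)C)CC[C@H](C(C)C)[C@@H](O[Si](C)(C)C(C)(C)C)C1
F7 | step 5 | (3S,4R)-3-(tert-butyldimethylsilyloxy)-4-isopropylcycloheptan-1-one | O=C1CCC[C@H](C(C)C)[C@@H](O[Si](C)(C)C(C)(C)C)C1
F8 | step 5 | lithium (5R,6S)-6-(tert-butyldimethylsilyloxy)-5-isopropylcyclohept-1-en-1-olate | [Li]OC1=CCC[C@H](C(C)C)[C@@H](O[Si](C)(C)C(C)(C)C)C1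
F9 | step 5 | (5R,6S)-6-(tert-butyldimethylsilyloxy)-5-isopropyl-1-(trimethylsilyloxy)cyclohept-1-ene | C[Si](C)(C)OC1=CCC[C@H](C(C)C)[C@@H](O[Si](C)(C)C(C)(C)C)C1
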